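**Plan**

- Retrosynthetic cuts, in order: C12=C13 (Wittig), C8=C17 (methylenation of a C8 ketone), C2–Cl (from the 2β-alcohol with inversion), one C4 methyl (hydromethylation of C4=CH2); then rings A and B open together through C2–C3 and C5–C10; last, C9–C10 (cuprate addition) and C5–C6 (Grignard coupling).
- Enabling feature: in ring A, C3–C4–C5 is a former prenyl group (C4 with its methyls, C3 once one of them) that can act twice as an ene donor, and C10–C1–C2 is a β-methyl enal (C10 the β-carbon, C2 the carbonyl carbon that ends as the C–Cl carbon) that can act twice as an enophile; C6–C9 of ring B is the tether.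
- Forward: the acyclic chain C2–C1–C10–C9–C8–C7–C6–C5–C4 is assembled; ring B (C5–C10) and then ring A (C2–C3) close in one Lewis-acid double-ene cascade, a formal (3+3) annulation; then C4 is methylated, C2 chlorinated, the imide side chain attached, and ring B adjusted to the C7 acetate and C8 methylidene.
- Stereochemistry: C7 and C8 come from L-tartaric acid (the C8 oxygen is later erased); C9 from an anti-selective cuprate addition; C5 and C10 from a chair transition state fixed by the trans-dioxolane and allylic strain; C2 from the second ene step followed by SN2 inversion.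

Key step: step 8

Remark: locants are labdane-type positions of the target (ring A = C1–C5, C10; ring B = C5–C10; C17 = exocyclic methylidene carbon; side chain C11–C16; α/β as in terpenoid drawings). The step 9 reagent, formaldehyde N-(octylsulfonyl)hydrazone, is assumed to be made beforehand from octane-1-sulfonohydrazide and formaldehyde and is not counted as a step.

**Route**

Step 1
Reactants: 1 (4S,5S)-2,2-dimethyl-1,3-dioxolane-4,5-dimethanol
Product: 2 [(4S,5S)-5-(hydroxymethyl)-2,2-dimethyl-1,3-dioxolan-4-yl]methyl 4-methylbenzenesulfonate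
Conditions: TsCl (1.05 equiv), Ag2O, KI (cat.), CH2Cl2, 0 °C to rt
Reagents that add atoms: 4-methylbenzenesulfonyl chloride, Cc1ccc(cc1)S(Cl)(=O)=O
Why: Silver-oxide-mediated monosulfonylation of a C2-symmetric diol, whose two hydroxyls are equivalent, so one monotosylate should form and no stereocentre is touched.

Step 2
Reactants: 2 monotosylate; 3 (2-methylprop-1-en-1-yl)magnesium bromide
Product: 4 [(4S,5S)-2,2-dimethyl-5-(3-methylbut-2-en-1-yl)-1,3-dioxolan-4-yl]methanol
Conditions: 3 (3 equiv), CuI (10 mol %), THF, −30 to 0 °C
Reagents that add atoms: none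
Why: Copper-catalysed Grignard cross-coupling with the primary tosylate forms C5–C6 and installs the prenyl group (C4 with both methyls), the free hydroxyl being carried as its magnesium alkoxide, whose cyclisation to a trans-fused bicyclic ether is too strained to compete.

Step 3
Reactants: 4 prenyl alcohol; 5 ethyl (triphenylphosphoranylidene)acetate
Product: 7 ethyl (2E)-3-[(4S,5S)-2,2-dimethyl-5-(3-methylbut-2-en-1-yl)-1,3-dioxolan-4-yl]prop-2-enoate, via aldehyde 6 (not isolated)
Conditions: Dess–Martin periodinane, CH2Cl2, 0 °C to rt; then 5, rt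
Reagents that add atoms: none
Why: Dess–Martin oxidation gives the epimerisable α-alkoxy aldehyde, which is trapped in the same flask by the stabilised ylide in an (E)-selective Wittig reaction.

Step 4
Reactants: 8 but-2-yn-1-ol
Product: 10 (2Z)-3-iodobut-2-en-1-ol, via cyclic alkenylalanate 9 (not isolated)
Conditions: NaAlH2(OCH2CH2OCH3)2 (Red-Al), Et2O, 0 °C to rt; then I2, THF, −78 to 0 °C
Reagents that add atoms: iodine, II
Why: Hydroxyl-directed trans-hydroalumination of the propargylic alcohol places aluminium on C3, and iodinolysis of the C–Al bond with retention gives the (Z)-iodoalkene (hydroalumination–iodination).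

Step 5
Reactants: 10 (2Z)-3-iodobut-2-en-1-ol
Product: 11 triethyl{[(2Z)-3-iodobut-2-en-1-yl]oxy}silane
Conditions: Et3SiCl, imidazole, CH2Cl2, 0 °C
Reagents that add atoms: chlorotriethylsilane, CC[Si](Cl)(CC)CC
Why: Standard O-silylation; the triethylsilyl ether is chosen because it can later be oxidised directly to the aldehyde.

Step 6
Reactants: 7 enoate; 11 (Z)-iodoalkene silyl ether
Product: 14 ethyl (3R,4Z)-3-[(4S,5S)-2,2-dimethyl-5-(3-methylbut-2-en-1-yl)-1,3-dioxolan-4-yl]-4-methyl-6-[(triethylsilyl)oxy]hex-4-enoate, via alkenyllithium 12 (not isolated), via lithium dialkenylcuprate 13 (not isolated)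
Conditions: 11 (2.2 equiv), t-BuLi (4.4 equiv), Et2O, −78 °C; CuI (1.1 equiv), −78 to −40 °C; then Me3SiCl and 7, −78 to −40 °C; aq NH4Cl
Reagents that add atoms: none
Why: Iodine–lithium exchange with retention, Gilman cuprate formation and silyl-chloride-accelerated 1,4-addition to the γ-alkoxy enoate, which should occur anti to the C8–O bond (Felkin–Anh-type conformer with C8–H eclipsing the alkene) and so set C9 as R while forming C9–C10.

Step 7
Reactants: 14 silyl ether
Product: 15 ethyl (3R,4Z)-3-[(4S,5S)-2,2-dimethyl-5-(3-methylbut-2-en-1-yl)-1,3-dioxolan-4-yl]-4-methyl-6-oxohex-4-enoate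
Conditions: (COCl)2, DMSO, CH2Cl2, −78 to −30 °C; Et3N, −78 to 0 °C
Reagents that add atoms: none
Why: Swern conditions cleave and oxidise a primary allylic triethylsilyl ether in one operation, giving the (Z)-enal without touching the ester or acetonide.

Step 8
Reactants: 15 (Z)-enal
Product: 17 tricyclic hydroxy ester (trans-decalin; 2β-OH axial; 4-methylidene; 5α-H; 10β-CH3; 7β,8α-O-isopropylidene; 9β-CH2CO2Et), via monocyclic ene adduct 16 (not isolated)
Conditions: Me2AlCl (3 equiv), CH2Cl2, −78 to −20 °C
Reagents that add atoms: none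
Why: Proposed new method: Me2AlCl binds the aldehyde, the prenyl alkene attacks the β-carbon C10 through C5 (6-exo closure of ring B with both π bonds exocyclic to the new ring; attack at the carbonyl carbon would need an eight-membered ring) and a prenyl methyl hydrogen passes to C1, so this conjugate ene reaction leaves an isopropenyl group (C4=C3) on C5 and an aluminium-bound aldehyde (C2) on the C1 methylene; the resulting 5-methylhex-5-enal array then closes ring A by a type 2 intramolecular carbonyl-ene reaction in which C3 adds to C2 through a six-membered chair and the remaining C4 methyl gives a hydrogen to oxygen, leaving the C2 alkoxide and C4=CH2. The closest known reaction type is the Me2AlCl-promoted sequential ene annulation of α,β-unsaturated aldehydes with simple alkenes to methylenecyclohexanols, together with Lewis-acid intramolecular ene cyclisation of 1,7-dienes; new here are the intramolecular first stage, the β,β-disubstituted enal that creates the C10 quaternary centre, and the closure of two rings in one operation. C5 and C10 are set in the chair transition state for ring B, whose fold is fixed by the trans-fused dioxolane on C7–C8 and the equatorial C9 side chain: allylic 1,3-strain in the (Z)-enal holds C9–H in the enal plane (C10 methyl axial, C1 equatorial), and the cis methyl of the prenyl group keeps C4 equatorial, which places the two arms trans-diequatorial as the trans-decalin requires. C2 is set in the second ene step, where hydrogen transfer to oxygen requires an axial C–O bond and should give the 2β-alcohol. The step needs 1,4- over 1,2-attack, proton transfer to the ene products in place of collapse of the zwitterion to a cyclobutane or dihydropyran, and survival of the acetonide and ester, which the ring-size bias, low temperature and the proton-scavenging methylaluminium reagent should secure.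

Step 9
Reactants: 17 tricyclic 4-methylidene alcohol
Product: 19 tricyclic hydroxy ester (trans-decalin; 2β-OH; 4,4-dimethyl; 5α-H; 10β-CH3; 7β,8α-O-isopropylidene; 9β-CH2CO2Et), via sulfonyl hydrazide 18 (not isolated)
Conditions: Fe(acac)3, PhSiH3, CH2=NNHSO2(n-C8H17), THF/MeOH, rt; then MeOH, 60 °C
Reagents that add atoms: formaldehyde N-(octylsulfonyl)hydrazone, C=NNS(=O)(=O)CCCCCCCC
Why: Metal-hydride hydrogen atom transfer to the 1,1-disubstituted alkene gives the tertiary C4 radical, which adds to the hydrazone, and heating the sulfonyl hydrazide expels sulfinate and N2 to leave the second C4 methyl (olefin hydromethylation); C4 is not a stereocentre in the product.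

Step 10
Reactants: 19 2β-alcohol
Product: 20 tricyclic chloro ester (trans-decalin; 2α-Cl equatorial; 4,4-dimethyl; 5α-H; 10β-CH3; 7β,8α-O-isopropylidene; 9β-CH2CO2Et)
Conditions: PPh3, CCl4, MeCN, 60 °C
Reagents that add atoms: tetrachloromethane, ClC(Cl)(Cl)Cl
Why: Appel reaction in which chloride displaces the axial 2β-alkoxyphosphonium group from the open α face with inversion (SN2), giving the equatorial 2α-chloride and relieving 1,3-diaxial strain with the C4 and C10 methyl groups.

Step 11
Reactants: 20 chloro ester
Product: 21 chloro aldehyde (as 20 but 9β-CH2CHO)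
Conditions: i-Bu2AlH (1.1 equiv), toluene/CH2Cl2, −78 °C; aq potassium sodium tartrate
Reagents that add atoms: none
Why: Low-temperature partial reduction of the ester stops at the aluminium hemiacetal, which releases the C12 aldehyde on work-up.

Step 12
Reactants: 22 maleimide
Product: 23 3-(triphenylphosphoranylidene)pyrrolidine-2,5-dione
Conditions: PPh3, acetone, reflux
Reagents that add atoms: triphenylphosphine, c1ccc(cc1)P(c1ccccc1)c1ccccc1
Why: Conjugate addition of the phosphine to maleimide followed by proton shift gives the imide-stabilised ylide.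

Step 13
Reactants: 21 chloro aldehyde; 23 ylide
Product: 24 (E)-alkylidene succinimide acetonide (as 20 but 9β-CH2CH=C13 of the pyrrolidine-2,5-dione)
Conditions: MeOH, 65 °C
Reagents that add atoms: none
Why: Wittig olefination with a stabilised ylide, which should give the (E)-alkylidene succinimide (C11 trans to the C16 carbonyl).

Step 14
Reactants: 24 acetonide
Product: 25 7β,8α-diol (2α-Cl; 4,4-dimethyl; 9β side chain with the (E)-alkylidene succinimide)
Conditions: AcOH/H2O (4:1), 45 °C
Reagents that add atoms: none
Why: Acid hydrolysis of the strained trans-fused isopropylidene acetal; no stereocentre is touched.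

Step 15
Reactants: 25 diol
Product: 26 7β-acetate 8α-alcohol
Conditions: Ac2O (1.1 equiv), pyridine, CH2Cl2, −20 to 0 °C
Reagents that add atoms: acetic anhydride, CC(=O)OC(C)=O
Why: Sterically controlled monoacylation, since the 7β-hydroxyl next to the C6 methylene should react before the 8α-hydroxyl, which is crowded by the substituted C9 next to quaternary C10.

Step 16
Reactants: 26 hydroxy acetate
Product: 27 7β-acetoxy-8-ketone
Conditions: Dess–Martin periodinane, CH2Cl2, rt
Reagents that add atoms: none
Why: Dess–Martin oxidation of the remaining secondary alcohol under neutral conditions, the equatorial C7 acetate and C9 side chain being the stable arrangement beside the ketone.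

Step 17
Reactants: 27 ketone
Product: 28 target (7β-acetoxy-2α-chloro-8(17)-ene with the (E)-alkylidene succinimide side chain)
Conditions: Zn, CH2Br2, TiCl4, THF/CH2Cl2, 0 °C to rt
Reagents that add atoms: dibromomethane, BrCBr
Why: Takai–Lombardo methylenation, whose non-basic zinc–titanium methylene reagent should convert the hindered, enolisable α-acetoxy ketone into the exocyclic alkene without epimerisation or acyl migration.

**Compound list**

1 | (4S,5S)-2,2-dimethyl-1,3-dioxolane-4,5-dimethanol (from L-tartaric acid) | OC[C@@H]1OC(C)(C)O[C@H]1CO | starting material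
2 | [(4S,5S)-5-(hydroxymethyl)-2,2-dimethyl-1,3-dioxolan-4-yl]methyl 4-methylbenzenesulfonate | OC[C@@H]1OC(C)(C)O[C@H]1COS(=O)(=O)c1ccc(C)cc1 | intermediate
3 | (2-methylprop-1-en-1-yl)magnesium bromide | CC(C)=C[Mg]Br | starting material
4 | [(4S,5S)-2,2-dimethyl-5-(3-methylbut-2-en-1-yl)-1,3-dioxolan-4-yl]methanol | OC[C@@H]1OC(C)(C)O[C@H]1CC=C(C)C | intermediate
5 | ethyl (triphenylphosphoranylidene)acetate | CCOC(=O)C=P(c1ccccc1)(c1ccccc1)c1ccccc1 | starting material
6 | (4R,5S)-2,2-dimethyl-5-(3-methylbut-2-en-1-yl)-1,3-dioxolane-4-carbaldehyde | O=C[C@@H]1OC(C)(C)O[C@H]1CC=C(C)C | intermediate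
7 | ethyl (2E)-3-[(4S,5S)-2,2-dimethyl-5-(3-methylbut-2-en-1-yl)-1,3-dioxolan-4-yl]prop-2-enoate | CCOC(=O)/C=C/[C@@H]1OC(C)(C)O[C@H]1CC=C(C)C | intermediate
8 | but-2-yn-1-ol | CC#CCO | starting material
9 | sodium cyclic alkenylalanate (five-membered O–Al–C3=C2–C1 ring; two 2-methoxyethoxy groups on aluminium) | [Na+].CC1=CCO[Al-]1(OCCOC)OCCOC | intermediate
10 | (2Z)-3-iodobut-2-en-1-ol | C/C(I)=C/CO | intermediate
11 | triethyl{[(2Z)-3-iodobut-2-en-1-yl]oxy}silane | C/C(I)=C/CO[Si](CC)(CC)CC | intermediate
12 | alkenyllithium from 11 (lithium in place of iodine; geometry retained) | C/C([Li])=C/CO[Si](CC)(CC)CC | intermediate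
13 | lithium dialkenylcuprate from 12 (two 4-(triethylsilyloxy)but-2-en-2-yl groups on copper; geometry retained) | [Li+].C/C(=C/CO[Si](CC)(CC)CC)[Cu-]/C(C)=C\CO[Si](CC)(CC)CC | intermediate
14 | ethyl (3R,4Z)-3-[(4S,5S)-2,2-dimethyl-5-(3-methylbut-2-en-1-yl)-1,3-dioxolan-4-yl]-4-methyl-6-[(triethylsilyl)oxy]hex-4-enoate | CCOC(=O)C[C@H](/C(C)=C\CO[Si](CC)(CC)CC)[C@@H]1OC(C)(C)O[C@H]1CC=C(C)C | intermediate
15 | ethyl (3R,4Z)-3-[(4S,5S)-2,2-dimethyl-5-(3-methylbut-2-en-1-yl)-1,3-dioxolan-4-yl]-4-methyl-6-oxohex-4-enoate | CCOC(=O)C[C@H](/C(C)=C\C=O)[C@@H]1OC(C)(C)O[C@H]1CC=C(C)C | intermediate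
16 | monocyclic ene adduct: ring B cyclohexane (C5–C10) trans-fused at C7/C8 to the 2,2-dimethyl-1,3-dioxolane; 5β-isopropenyl (5α-H); 10β-CH3; 10α-CH2CHO; 9β-CH2CO2Et | CC1(C)O[C@H]2C[C@@H](C(C)=C)[C@](C)(CC=O)[C@@H](CC(=O)OCC)[C@@H]2O1 | intermediate
17 | tricyclic hydroxy ester: trans-decalin; 2β-OH (axial); 4-methylidene; 5α-H; 10β-CH3; 7β,8α-O-isopropylidene; 9β-CH2CO2Et | CC1(C)O[C@H]2C[C@H]3C(=C)C[C@@H](O)C[C@]3(C)[C@@H](CC(=O)OCC)[C@@H]2O1 | intermediate
18 | sulfonyl hydrazide: as 17 but C4 bears CH3 and CH2NHNHSO2(n-C8H17) (either C4 epimer) | CC1(C)O[C@H]2C[C@H]3C(C)(CNNS(=O)(=O)CCCCCCCC)C[C@@H](O)C[C@]3(C)[C@@H](CC(=O)OCC)[C@@H]2O1 | intermediate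
19 | tricyclic hydroxy ester: as 17 but 4,4-dimethyl | CC1(C)O[C@H]2C[C@H]3C(C)(C)C[C@@H](O)C[C@]3(C)[C@@H](CC(=O)OCC)[C@@H]2O1 | intermediate
20 | tricyclic chloro ester: as 19 but 2α-Cl (equatorial) in place of 2β-OH | CC1(C)O[C@H]2C[C@H]3C(C)(C)C[C@H](Cl)C[C@]3(C)[C@@H](CC(=O)OCC)[C@@H]2O1 | intermediate
21 | chloro aldehyde: as 20 but 9β-CH2CHO | CC1(C)O[C@H]2C[C@H]3C(C)(C)C[C@H](Cl)C[C@]3(C)[C@@H](CC=O)[C@@H]2O1 | intermediate
22 | maleimide (1H-pyrrole-2,5-dione) | O=C1C=CC(=O)N1 | starting material
23 | 3-(triphenylphosphoranylidene)pyrrolidine-2,5-dione | O=C1CC(=P(c2ccccc2)(c2ccccc2)c2ccccc2)C(=O)N1 | intermediate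
24 | acetonide with side chain: as 20 but 9β-CH2CH= joined (E) to C3 of pyrrolidine-2,5-dione | CC1(C)O[C@H]2C[C@H]3C(C)(C)C[C@H](Cl)C[C@]3(C)[C@@H](C/C=C4\CC(=O)NC4=O)[C@@H]2O1 | intermediate
25 | 7β,8α-diol: trans-decalin; 2α-Cl; 4,4-dimethyl; 10β-CH3; 9β side chain with (E)-alkylidene succinimide | O[C@H]1C[C@H]2C(C)(C)C[C@H](Cl)C[C@]2(C)[C@@H](C/C=C3\CC(=O)NC3=O)[C@@H]1O | intermediate
26 | 7β-acetate of 25 (8α-OH free) | CC(=O)O[C@H]1C[C@H]2C(C)(C)C[C@H](Cl)C[C@]2(C)[C@@H](C/C=C3\CC(=O)NC3=O)[C@@H]1O | intermediate
27 | 7β-acetoxy-8-ketone | CC(=O)O[C@H]1C[C@H]2C(C)(C)C[C@H](Cl)C[C@]2(C)[C@@H](C/C=C3\CC(=O)NC3=O)C1=O | intermediate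
28 | target: 7β-acetoxy-2α-chloro-8(17)-methylidene trans-decalin with 9β-CH2CH= (E) succinimide side chain | C=C1[C@@H](OC(C)=O)C[C@H]2C(C)(C)C[C@H](Cl)C[C@]2(C)[C@H]1C/C=C1\CC(=O)NC1=O | target

**Step count and risks**

Total: 17 steps. Longest linear sequence: 14 steps (steps 1–3, 6–11, 13–17).

Step 8 (the labelled step) is the most likely to fail. The zwitterion formed in the first closure may collapse to a cyclobutane or dihydropyran instead of transferring a proton, facial control in the ring B closure may be insufficient, the Lewis acid may open the acetonide, or the carbonyl-ene stage may stall. The fallback uses known chemistry and gives up the cascade for two separate, individually precedented ene reactions. It sets out from 15: a ZnBr2-mediated intramolecular conjugate ene reaction (CH2Cl2, 0 °C, the known cyclisation of 1,7-dienes bearing an electron-poor enophile) is stopped at the ring B aldehyde 16, which is isolated. The isolated 16 is then closed by the established type 2 carbonyl-ene cyclisation of 5-methylhex-5-enals (Me2AlCl, −78 °C), and the route is rejoined at 17. No compound outside the list arises (F0).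

Step 10 is the next most likely to fail. The axial alkoxyphosphonium ion may undergo E2 elimination, activation of the hindered axial hydroxyl may be slow, or step 8 may have delivered the alcohol with the other configuration. The fallback does not depend on the C2–O configuration. It sets out from 19: acylation with PhOC(S)Cl, pyridine and DMAP gives the O-phenyl thionocarbonate F1. Barton–McCombie deoxygenation (Bu3SnH, AIBN, toluene, 90 °C) gives the 2-deoxy ester F2. Site-selective aliphatic C–H chlorination with N-tert-butyl-N-chloro-3,5-bis(trifluoromethyl)benzamide under visible light (benzene, 55 °C) then attacks the accessible C2 methylene, and chlorine is transferred to the C2 radical from the α face because the axial β face is shielded by the C4 and C10 methyl groups. The route is rejoined at 20.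

Step 17 is the third. The imide N–H may quench the methylene reagent, the hindered ketone may convert incompletely, or the adjacent acetate may migrate or be lost. The fallback is a Peterson olefination, setting out from 27: addition of Me3SiCH2Li/CeCl3 (excess, THF, −78 °C; the imide is carried as its salt) from the open α face gives the β-hydroxysilane F3. Acid-induced elimination (HF·pyridine, MeCN, 0 °C) then gives 28.

Further compounds
F0 | step 8 | none | none
F1 | step 10 | O-phenyl thionocarbonate of 19 (2β-OC(=S)OPh) | CC1(C)O[C@H]2C[C@H]3C(C)(C)C[C@@H](OC(=S)Oc4ccccc4)C[C@]3(C)[C@@H](CC(=O)OCC)[C@@H]2O1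
F2 | step 10 | 2-deoxy ester (as 19 with CH2 at C2) | CC1(C)O[C@H]2C[C@H]3C(C)(C)CCC[C@]3(C)[C@@H](CC(=O)OCC)[C@@H]2O1
F3 | step 17 | β-hydroxysilane (as 27 but C8 bears 8β-OH and 8α-CH2SiMe3) | CC(=O)O[C@H]1C[C@H]2C(C)(C)C[C@H](Cl)C[C@]2(C)[C@@H](C/C=C3\CC(=O)NC3=O)[C@]1(O)C[Si](C)(C)C
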